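**Retrosynthetic overview**

1. Target 24 ⇐ tetra-MOM flavanone 23 ⇐ achiral aldehyde 22: ring C is closed last by joining C3 to C4 in an enantioselective rhodium-catalysed intramolecular alkene hydroacylation, which also creates the C4 ketone and the C2 stereocentre.
2. Enabling feature: in 22 the formyl C–H (future C4–H) on ring A stands ortho to O1, and O1 carries the 1-arylvinyl group C2(=C3H2)–ring B, so the terminal C3 methylene lies five atoms from the acyl carbon and C2 is prochiral.
3. 22 ⇐ aryl bromide 19 (Br/Li exchange, DMF) ⇐ aryl ester 17 (carbonyl methylenation supplies C3) ⇐ phenol 12 + acid 16 (ring B and C2).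
4. 12 ⇐ 2,4,6-trihydroxybenzaldehyde 1: the para oxygen (future O1) takes a 1,1-dimethylpropargyl group that an aromatic Claisen rearrangement moves to C8 as prenyl; bromine marks C4a; the formyl group becomes the (E)-3-methylbut-1-enyl chain at C6.
5. Ring order: rings A and B are bought as benzene rings; ring C is the only ring formed (step 11); the four MOM groups are removed last.

Key step: step 11

Remark: the sense of induction of DTBM-SEGPHOS on this substrate class is not assigned in advance; the first run shows which ligand enantiomer gives the 2S series, and that one is used.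

**Route**

Step 1
Reactants: 1 2,4,6-trihydroxybenzaldehyde; 2 3-chloro-3-methylbut-1-yne
Product: 3 2,6-dihydroxy-4-[(2-methylbut-3-yn-2-yl)oxy]benzaldehyde
Conditions: CuCl2·2H2O (1 mol %), DBU, MeCN, −5 → 0 °C
Reagents that add atoms: 3-chloro-3-methylbut-1-yne, C#CC(C)(C)Cl
Why: Copper-catalysed propargylic O-alkylation of a phenol should take place at the 4-OH, the only hydroxyl that is not hydrogen-bonded to the formyl group and the most acidic one, leaving the two chelated ortho hydroxyls free.

Step 2
Reactants: 3 2,6-dihydroxy-4-[(2-methylbut-3-yn-2-yl)oxy]benzaldehyde; 4 chloromethyl methyl ether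
Product: 5 2,6-bis(methoxymethoxy)-4-[(2-methylbut-3-yn-2-yl)oxy]benzaldehyde
Conditions: MOMCl, i-Pr2NEt, n-Bu4NI (cat.), CH2Cl2, 0 → 40 °C
Reagents that add atoms: chloromethyl methyl ether, COCCl
Why: Williamson-type acetal formation with excess reagent should cap both chelated phenols as MOM ethers, which survive the later Grignard, organolithium, titanium carbene and rhodium steps.

Step 3
Reactants: 5 2,6-bis(methoxymethoxy)-4-[(2-methylbut-3-yn-2-yl)oxy]benzaldehyde; 6 N-bromosuccinimide
Product: 7 3-bromo-2,6-bis(methoxymethoxy)-4-[(2-methylbut-3-yn-2-yl)oxy]benzaldehyde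
Conditions: NBS (1.0 equiv), MeCN, −20 → 0 °C, dark
Reagents that add atoms: N-bromosuccinimide, O=C1CCC(=O)N1Br
Why: Electrophilic aromatic bromination should give the monobromide because the two free ring positions are equivalent, each is flanked by two oxygens, the first bromine deactivates the ring and the terminal alkyne is inert to NBS; the bromine is the placeholder for the later formyl carbon C4.

Step 4
Reactants: 7 3-bromo-2,6-bis(methoxymethoxy)-4-[(2-methylbut-3-yn-2-yl)oxy]benzaldehyde
Product: 8 3-bromo-2,6-bis(methoxymethoxy)-4-[(2-methylbut-3-en-2-yl)oxy]benzaldehyde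
Conditions: H2 (1 atm), Pd/CaCO3–Pb(OAc)2 (Lindlar catalyst), quinoline, EtOAc, rt
Reagents that add atoms: none
Why: Lindlar semi-hydrogenation should stop at the terminal alkene and leave the aryl bromide and the aldehyde untouched.

Step 5
Reactants: 8 3-bromo-2,6-bis(methoxymethoxy)-4-[(2-methylbut-3-en-2-yl)oxy]benzaldehyde; 9 isobutylmagnesium bromide
Product: 11 2-bromo-1-[(2-methylbut-3-en-2-yl)oxy]-3,5-bis(methoxymethoxy)-4-[(E)-3-methylbut-1-enyl]benzene, via benzylic carbinol 10 (not isolated)
Conditions: i-BuMgBr, THF, −78 → 0 °C; aq. NH4Cl; then Burgess reagent (MeO2CN–SO2–NEt3 inner salt), PhMe, 50 °C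
Reagents that add atoms: isobutylmagnesium bromide, CC(C)C[Mg]Br
Why: Grignard addition followed by Burgess dehydration (syn elimination through the sulfamate ester) should give the E-alkene, since only the CH2 group offers β-hydrogens and the conformer with aryl and isopropyl apart is favoured; the racemic carbinol centre of 10 is destroyed in the same operation.

Step 6
Reactants: 11 2-bromo-1-[(2-methylbut-3-en-2-yl)oxy]-3,5-bis(methoxymethoxy)-4-[(E)-3-methylbut-1-enyl]benzene
Product: 12 2-bromo-3,5-bis(methoxymethoxy)-4-[(E)-3-methylbut-1-enyl]-6-(3-methylbut-2-enyl)phenol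
Conditions: PhNEt2, 130 °C, Ar
Reagents that add atoms: none
Why: Aromatic Claisen rearrangement of the tertiary allyl aryl ether should deliver the prenyl group to the only free ortho position (the other carries bromine) and free the phenol that becomes O1, the amine solvent suppressing ionisation of the ether.

Step 7
Reactants: 13 2,4-dihydroxybenzoic acid; 4 chloromethyl methyl ether; 14 lithium hydroxide
Product: 16 2,4-bis(methoxymethoxy)benzoic acid, via methoxymethyl ester 15 (not isolated)
Conditions: MOMCl, i-Pr2NEt, CH2Cl2, 0 → 40 °C; then LiOH, THF–MeOH–H2O, rt; 1 M HCl to pH 4, 0 °C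
Reagents that add atoms: chloromethyl methyl ether, COCCl; lithium hydroxide, [Li+].[OH-]
Why: Exhaustive MOM protection followed by saponification should cleave only the MOM ester by acyl substitution, because aryl MOM ethers are stable to hydroxide.

Step 8
Reactants: 12 2-bromo-3,5-bis(methoxymethoxy)-4-[(E)-3-methylbut-1-enyl]-6-(3-methylbut-2-enyl)phenol; 16 2,4-bis(methoxymethoxy)benzoic acid
Product: 17 2-bromo-3,5-bis(methoxymethoxy)-4-[(E)-3-methylbut-1-enyl]-6-(3-methylbut-2-enyl)phenyl 2,4-bis(methoxymethoxy)benzoate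
Conditions: EDC·HCl, DMAP, CH2Cl2, rt
Reagents that add atoms: 2,4-bis(methoxymethoxy)benzoic acid, OC(=O)c1ccc(OCOC)cc1OCOC
Why: Steglich esterification through the acylpyridinium ion should acylate the hindered phenol, the only free hydroxyl, under conditions that spare the MOM ethers.

Step 9
Reactants: 17 2-bromo-3,5-bis(methoxymethoxy)-4-[(E)-3-methylbut-1-enyl]-6-(3-methylbut-2-enyl)phenyl 2,4-bis(methoxymethoxy)benzoate; 18 Tebbe reagent
Product: 19 1-{1-[2-bromo-3,5-bis(methoxymethoxy)-4-[(E)-3-methylbut-1-enyl]-6-(3-methylbut-2-enyl)phenoxy]ethenyl}-2,4-bis(methoxymethoxy)benzene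
Conditions: Cp2Ti(μ-Cl)(μ-CH2)AlMe2 (Tebbe reagent), pyridine (cat.), THF–PhMe, −40 °C → rt; aq. NaOH quench; basic alumina
Reagents that add atoms: Tebbe reagent, C[Al-]1(C)C[Ti](C2C=CC=C2)(C2C=CC=C2)[Cl+]1
Why: Tebbe methylenation of an aryl benzoate (oxatitanacyclobutane formation and cycloreversion) should turn the ester carbonyl into the 1-arylvinyl ether and so supply C3; no other carbonyl is present, which is why the formyl group is introduced only afterwards.

Step 10
Reactants: 19 1-{1-[2-bromo-3,5-bis(methoxymethoxy)-4-[(E)-3-methylbut-1-enyl]-6-(3-methylbut-2-enyl)phenoxy]ethenyl}-2,4-bis(methoxymethoxy)benzene; 20 N,N-dimethylformamide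
Product: 22 2-{[1-(2,4-bis(methoxymethoxy)phenyl)ethenyl]oxy}-4,6-bis(methoxymethoxy)-5-[(E)-3-methylbut-1-enyl]-3-(3-methylbut-2-enyl)benzaldehyde, via aryllithium 21 (not isolated)
Conditions: n-BuLi, THF, −78 °C; DMF, −78 → −20 °C; pH 7 buffer
Reagents that add atoms: N,N-dimethylformamide, CN(C)C=O
Why: Bromine–lithium exchange is faster at −78 °C than any deprotonation, and the aryllithium flanked by two oxygens should be formylated by DMF (Bouveault formylation), the neutral work-up keeping the acid-labile enol ether.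

Step 11
Reactants: 22 2-{[1-(2,4-bis(methoxymethoxy)phenyl)ethenyl]oxy}-4,6-bis(methoxymethoxy)-5-[(E)-3-methylbut-1-enyl]-3-(3-methylbut-2-enyl)benzaldehyde
Product: 23 (2S)-2-[2,4-bis(methoxymethoxy)phenyl]-5,7-bis(methoxymethoxy)-6-[(E)-3-methylbut-1-enyl]-8-(3-methylbut-2-enyl)chroman-4-one
Conditions: [Rh(cod)Cl]2 (2.5 mol %), DTBM-SEGPHOS (5.5 mol %; ligand enantiomer chosen for the 2S ketone), NaB[3,5-(CF3)2C6H3]4 (5 mol %), THF, 60 °C
Reagents that add atoms: none
Why: Proposed new method: a cationic monovalent rhodium bisphosphine complex should insert into the formyl C–H bond of 22 with the enol ether alkene bound to the metal, the acyl hydride of trivalent rhodium should add across the C2=C3 bond with hydride to C2 and rhodium to the terminal C3, and C–C reductive elimination from the seven-membered acyl(alkyl)rhodacycle should form the C3–C4 bond and return the catalyst. The closest known reaction type is the enantioselective rhodium-catalysed intramolecular hydroacylation of 1,1-disubstituted alkenes held on a carbon or nitrogen tether (α-substituted 2-vinylbenzaldehydes to 3-substituted indanones, ortho-allylbenzaldehydes to tetralones, N-vinyl- and N-allylindole-2-carbaldehydes to fused ketones); what is new is the oxygen tether, that is an aryl 1-arylvinyl ether as the alkene. Ring C closes in the endo sense (formally 6-endo-trig, anti-Markovnikov hydroacylation), because the exo course would need a tertiary alkyl rhodium at C2 and would give a five-membered benzofuranone with a quaternary carbon. The C2 stereocentre is created when hydride is delivered to one face of the prochiral alkene and is under catalyst control alone: the C2-symmetric bisphosphine differentiates ring B from the aryloxy oxygen on C2, and the alkene has no E/Z isomers that could lead to the other configuration. The step needs chemoselectivity among four alkenes, which the substrate secures because both positions ortho to the formyl group carry oxygen, only O1 holds an alkene within reach, and the prenyl and methylbutenyl groups are meta to the acyl rhodium centre. It also needs reductive elimination to outrun decarbonylation and β-aryloxy elimination, which alkene chelation and the electron-poor cationic metal with a bulky wide-bite-angle ligand are expected to favour.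

Step 12
Reactants: 23 (2S)-2-[2,4-bis(methoxymethoxy)phenyl]-5,7-bis(methoxymethoxy)-6-[(E)-3-methylbut-1-enyl]-8-(3-methylbut-2-enyl)chroman-4-one
Product: 24 (2S)-2-(2,4-dihydroxyphenyl)-5,7-dihydroxy-6-[(E)-3-methylbut-1-enyl]-8-(3-methylbut-2-enyl)chroman-4-one
Conditions: TMSOTf, 2,2'-bipyridyl, CH2Cl2, 0 °C → rt; then H2O, rt; pH 6 work-up
Reagents that add atoms: none
Why: Silyl triflate–bipyridyl acetal exchange should convert the four aryl MOM ethers into trimethylsilyl ethers that water hydrolyses, without free protic acid or base, so that the prenyl group, the electron-rich styrene-type alkene and the benzylic C2–O1 bond (ring opening would racemise C2) are expected to be left alone and the 2S configuration to be kept.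

**Compound list**

1 | 2,4,6-trihydroxybenzaldehyde | O=Cc1c(O)cc(O)cc1O | starting material
2 | 3-chloro-3-methylbut-1-yne | C#CC(C)(C)Cl | starting material
3 | 2,6-dihydroxy-4-[(2-methylbut-3-yn-2-yl)oxy]benzaldehyde | O=Cc1c(O)cc(OC(C)(C)C#C)cc1O | intermediate
4 | chloromethyl methyl ether | COCCl | starting material
5 | 2,6-bis(methoxymethoxy)-4-[(2-methylbut-3-yn-2-yl)oxy]benzaldehyde | O=Cc1c(OCOC)cc(OC(C)(C)C#C)cc1OCOC | intermediate
6 | N-bromosuccinimide | O=C1CCC(=O)N1Br | starting material
7 | 3-bromo-2,6-bis(methoxymethoxy)-4-[(2-methylbut-3-yn-2-yl)oxy]benzaldehyde | O=Cc1c(OCOC)c(Br)c(OC(C)(C)C#C)cc1OCOC | intermediate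
8 | 3-bromo-2,6-bis(methoxymethoxy)-4-[(2-methylbut-3-en-2-yl)oxy]benzaldehyde | O=Cc1c(OCOC)c(Br)c(OC(C)(C)C=C)cc1OCOC | intermediate
9 | isobutylmagnesium bromide | CC(C)C[Mg]Br | starting material
10 | 1-{3-bromo-2,6-bis(methoxymethoxy)-4-[(2-methylbut-3-en-2-yl)oxy]phenyl}-3-methylbutan-1-ol (racemic, not isolated) | CC(C)CC(O)c1c(OCOC)c(Br)c(OC(C)(C)C=C)cc1OCOC | intermediate
11 | 2-bromo-1-[(2-methylbut-3-en-2-yl)oxy]-3,5-bis(methoxymethoxy)-4-[(E)-3-methylbut-1-enyl]benzene | CC(C)/C=C/c1c(OCOC)c(Br)c(OC(C)(C)C=C)cc1OCOC | intermediate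
12 | 2-bromo-3,5-bis(methoxymethoxy)-4-[(E)-3-methylbut-1-enyl]-6-(3-methylbut-2-enyl)phenol | CC(C)/C=C/c1c(OCOC)c(Br)c(O)c(CC=C(C)C)c1OCOC | intermediate
13 | 2,4-dihydroxybenzoic acid | OC(=O)c1ccc(O)cc1O | starting material
14 | lithium hydroxide | [Li+].[OH-] | starting material
15 | methoxymethyl 2,4-bis(methoxymethoxy)benzoate (not isolated) | COCOC(=O)c1ccc(OCOC)cc1OCOC | intermediate
16 | 2,4-bis(methoxymethoxy)benzoic acid | OC(=O)c1ccc(OCOC)cc1OCOC | intermediate
17 | 2-bromo-3,5-bis(methoxymethoxy)-4-[(E)-3-methylbut-1-enyl]-6-(3-methylbut-2-enyl)phenyl 2,4-bis(methoxymethoxy)benzoate | CC(C)/C=C/c1c(OCOC)c(Br)c(OC(=O)c2ccc(OCOC)cc2OCOC)c(CC=C(C)C)c1OCOC | intermediate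
18 | Tebbe reagent, Cp2Ti(μ-Cl)(μ-CH2)AlMe2 (four-membered Ti–CH2–Al–Cl ring, the chloride bridge drawn as a Cl→Al donor bond with formal charges) | C[Al-]1(C)C[Ti](C2C=CC=C2)(C2C=CC=C2)[Cl+]1 | starting material
19 | 1-{1-[2-bromo-3,5-bis(methoxymethoxy)-4-[(E)-3-methylbut-1-enyl]-6-(3-methylbut-2-enyl)phenoxy]ethenyl}-2,4-bis(methoxymethoxy)benzene | CC(C)/C=C/c1c(OCOC)c(Br)c(OC(=C)c2ccc(OCOC)cc2OCOC)c(CC=C(C)C)c1OCOC | intermediate
20 | N,N-dimethylformamide | CN(C)C=O | starting material
21 | aryllithium from 19, lithium in place of bromine (not isolated) | CC(C)/C=C/c1c(OCOC)c([Li])c(OC(=C)c2ccc(OCOC)cc2OCOC)c(CC=C(C)C)c1OCOC | intermediate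
22 | 2-{[1-(2,4-bis(methoxymethoxy)phenyl)ethenyl]oxy}-4,6-bis(methoxymethoxy)-5-[(E)-3-methylbut-1-enyl]-3-(3-methylbut-2-enyl)benzaldehyde | CC(C)/C=C/c1c(OCOC)c(C=O)c(OC(=C)c2ccc(OCOC)cc2OCOC)c(CC=C(C)C)c1OCOC | intermediate
23 | (2S)-2-[2,4-bis(methoxymethoxy)phenyl]-5,7-bis(methoxymethoxy)-6-[(E)-3-methylbut-1-enyl]-8-(3-methylbut-2-enyl)chroman-4-one | CC(C)=CCc1c(OCOC)c(/C=C/C(C)C)c(OCOC)c2c1O[C@H](c1ccc(OCOC)cc1OCOC)CC2=O | intermediate
24 | (2S)-2-(2,4-dihydroxyphenyl)-5,7-dihydroxy-6-[(E)-3-methylbut-1-enyl]-8-(3-methylbut-2-enyl)chroman-4-one | CC(C)=CCc1c(O)c(/C=C/C(C)C)c(O)c2c1O[C@H](c1ccc(O)cc1O)CC2=O | target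

**Step count and risks**

Total step count: 12. Longest linear sequence: 11 (steps 1–6 and 8–12).

Steps most likely to fail:

Step 11 (proposed new method). The acyl rhodium hydride may lose carbon monoxide before the alkene inserts, the alkyl rhodium intermediate may undergo β-aryloxy elimination that cleaves O1–C2, closure may take the exo course, or facial discrimination at C2 may be poor. The fallback uses known chemistry and closes ring C at O1–C2 instead. It sets out from phenol 12, which O,C-dilithiation (n-BuLi, 2.2 equiv, THF, −78 °C) and acylation with N-methoxy-N-methylacetamide should convert into the ortho-hydroxyacetophenone F1. Claisen–Schmidt condensation with 2,4-bis(methoxymethoxy)benzaldehyde (KOH, EtOH, rt) should give the 2'-hydroxychalcone F2, whose only free phenol is the future O1. Oxa-Michael closure (NaOAc, EtOH, reflux) should give the racemic flavanone F3. Kinetic resolution by asymmetric transfer hydrogenation (RuCl(p-cymene)[(R,R)-TsDPEN], HCO2H–Et3N, EtOAc, rt, stopped near half conversion; the other catalyst antipode if the sense is reversed) is expected to reduce the 2R enantiomer to the cis-flavan-4-ol F4 and to leave the 2S ketone. This ketone is compound 23, where the route is rejoined.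

Step 9. Methylenation may be slow at a carbonyl shielded by three ortho substituents, the aluminium component may strip MOM groups, and the electron-rich enol ether may hydrolyse during work-up. The fallback builds the enol ether by alkylation and elimination, without titanium. It sets out from phenol 12, which is O-alkylated with methyl 2-bromo-2-[2,4-bis(methoxymethoxy)phenyl]acetate (Cs2CO3, DMF, rt) to the α-aryloxy ester F5. Reduction (LiBH4, THF, 0 °C) should give the primary alcohol F6, and I2, PPh3 and imidazole (CH2Cl2, 0 °C) the primary iodide F7. Base-induced elimination of hydrogen iodide (KOtBu, THF, 0 °C), which removes the benzylic α-oxy hydrogen, should give compound 19, where the route is rejoined.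

Step 5. The branched Grignard reagent may transfer a β-hydride (reduction instead of addition), and the dehydration may ionise to a benzylic cation that is trapped by an ortho MOM oxygen or gives E/Z mixtures. The fallback replaces addition and dehydration by a one-step Julia–Kocienski olefination. It sets out from aldehyde 8, which is treated with the potassium salt of 5-(2-methylpropylsulfonyl)-1-phenyl-1H-tetrazole (KHMDS, DME, −60 °C → rt). This should give the E-alkene 11 directly, where the route is rejoined; no new isolated compound lies on this way.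

**Further compounds**

F1 | step 11 | 1-{2-hydroxy-4,6-bis(methoxymethoxy)-5-[(E)-3-methylbut-1-enyl]-3-(3-methylbut-2-enyl)phenyl}ethan-1-one | CC(C)/C=C/c1c(OCOC)c(C(C)=O)c(O)c(CC=C(C)C)c1OCOC
F2 | step 11 | (E)-3-[2,4-bis(methoxymethoxy)phenyl]-1-{2-hydroxy-4,6-bis(methoxymethoxy)-5-[(E)-3-methylbut-1-enyl]-3-(3-methylbut-2-enyl)phenyl}prop-2-en-1-one | CC(C)/C=C/c1c(OCOC)c(C(=O)/C=C/c2ccc(OCOC)cc2OCOC)c(O)c(CC=C(C)C)c1OCOC
F3 | step 11 | racemic 2-[2,4-bis(methoxymethoxy)phenyl]-5,7-bis(methoxymethoxy)-6-[(E)-3-methylbut-1-enyl]-8-(3-methylbut-2-enyl)chroman-4-one | CC(C)=CCc1c(OCOC)c(/C=C/C(C)C)c(OCOC)c2c1OC(c1ccc(OCOC)cc1OCOC)CC2=O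
F4 | step 11 | (2R,4R)-2-[2,4-bis(methoxymethoxy)phenyl]-5,7-bis(methoxymethoxy)-6-[(E)-3-methylbut-1-enyl]-8-(3-methylbut-2-enyl)chroman-4-ol | CC(C)=CCc1c(OCOC)c(/C=C/C(C)C)c(OCOC)c2c1O[C@@H](c1ccc(OCOC)cc1OCOC)C[C@H]2O
F5 | step 9 | methyl 2-[2,4-bis(methoxymethoxy)phenyl]-2-{2-bromo-3,5-bis(methoxymethoxy)-4-[(E)-3-methylbut-1-enyl]-6-(3-methylbut-2-enyl)phenoxy}acetate (racemic) | CC(C)/C=C/c1c(OCOC)c(Br)c(OC(C(=O)OC)c2ccc(OCOC)cc2OCOC)c(CC=C(C)C)c1OCOC
F6 | step 9 | 2-[2,4-bis(methoxymethoxy)phenyl]-2-{2-bromo-3,5-bis(methoxymethoxy)-4-[(E)-3-methylbut-1-enyl]-6-(3-methylbut-2-enyl)phenoxy}ethan-1-ol (racemic) | CC(C)/C=C/c1c(OCOC)c(Br)c(OC(CO)c2ccc(OCOC)cc2OCOC)c(CC=C(C)C)c1OCOC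
F7 | step 9 | 1-{1-[2-bromo-3,5-bis(methoxymethoxy)-4-[(E)-3-methylbut-1-enyl]-6-(3-methylbut-2-enyl)phenoxy]-2-iodoethyl}-2,4-bis(methoxymethoxy)benzene (racemic) | CC(C)/C=C/c1c(OCOC)c(Br)c(OC(CI)c2ccc(OCOC)cc2OCOC)c(CC=C(C)C)c1OCOC
F0 | step 5 | none | none
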